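**Compound numbers used throughout** (names and SMILES are in the list after the steps): 1 dione, 2 mono-ketal, 3 methylated ketone, 4 enol triflate, 5 ethoxyvinyl diene (not isolated), 6 methyl ketone, 7 silyloxydiene, 8 but-2-ynoic acid, 9 oxazolidin-2-one, 10 mixed anhydride (not isolated), 11 ynoyl imide, 12 cycloadduct, 13 C11 allylic alcohol, 14 and 15 deconjugated ketones (not isolated), 16 enedione alcohol, 17 triol, 18 diol enone, 19 umbelliferone, 20 ferocaulidin.

## Analysis of the target

Ferocaulidin 20 is a drimane sesquiterpene ether of umbelliferone: a trans-fused decalin in which ring A (C1–C5, C10) carries an axial secondary alcohol at C3 and a gem-dimethyl group at C4, and ring B (C5–C10) is a cyclohexenone with the C6 ketone, the C7=C8 double bond bearing the C12 methyl, and C9 bearing the C11 methylene that is joined through oxygen to C7 of the coumarin. Drimane numbering is used for all decalins (C11 on C9, C12 on C8, C13 and C14 on C4, C15 on C10). The four stereocentres are 3S, 5S, 9R and 10S: the C15 methyl on the quaternary C10 and the C11 group on C9 are cis, whereas H5, H9 and the C3 hydroxyl lie on the opposite face, so the ring fusion is trans, C11 is pseudo-equatorial and the C3 hydroxyl is axial. C5 is alpha and C9 is gamma to the enone carbonyl, so both can epimerise, and the aryloxy group sits in a vinylogous beta position (O–C11–C9(H)–C8=C7–C6=O), so base can expel umbelliferone; the coumarin lactone itself tolerates neither hydride nor strong base. The difficulty is the fully substituted C10, wedged between the C9 stereocentre and the C4 quaternary carbon, and the need to fix its absolute configuration from achiral material before C5, C9 and C3 are set relative to it. The route rests on the fact that C6 with its oxygen and C7 can be the enol-silane arm of a 2-silyloxydiene built on ring A (C7=C6(OSi)–C5=C10), while C8 with C12 and C9 with C11 are exactly the two alkyne carbons and their substituents of a but-2-ynoyl unit. A [4+2] addition of these two pieces forms C7–C8 and C9–C10, closes ring B, creates C10 as the only stereocentre, and leaves ring B at an oxidation level from which the enone follows by hydrolysis and a double-bond shift.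

## Retrosynthetic reasoning

**20 to 18 and 19 (C11–O bond).** The aryl ether is cut last because the coumarin would not survive the hydride steps and because the finished ether is prone to elimination. The forward reaction is a redox condensation under near-neutral conditions between phenol 19 and the primary alcohol of 18, which must react in preference to the axial, neopentyl C3 alcohol.

**18 to 17 to 16 (oxidation levels at C3 and C6).** The C3 alcohol is taken back to a ketone so that everything before 16 is free of a C3 stereocentre. A bulky hydride then delivers the axial alcohol on the trans-decalin. The C6 enone may be reduced in the same operation, so an allylic-selective oxidation (17 to 18) is planned to restore it without touching the other two hydroxyl groups.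

**16 to 13 (C5–H, C9–H and both carbonyls).** Enedione 16 is the hydrolysis and isomerisation product of 13, in which C6 is masked as a silyl enol ether, C3 as a dioxolane, and the double bond sits at C8=C9. Going forward, protonation at C5 sets the trans ring fusion (via 14), the ketal is lost (15), and a proton placed on C9 through the dienol moves the double bond into conjugation and sets C9. Both hydrogens must arrive on the face opposite the C10 methyl.

**13 to 12 (C11 oxidation level).** The primary allylic alcohol comes from hydride cleavage of the acyl oxazolidinone, which is kept until then because it is the two-point binding handle for the chiral Lewis acid.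

**12 to 7 and 11 (C7–C8 and C9–C10, ring B).** This is the key disconnection. It is made here because it severs ring B into an achiral ring A diene and a three-carbon-plus-methyl alkyne, each available in a few steps, and because it builds the quaternary C10 in the same event that closes the ring. The forward reaction must join the nucleophilic C7 to C8 and the hindered C10 to C9, and must choose one face of C10 under the influence of a chiral copper–bisoxazoline complex bound to the imide.

**11 to 8 and 9 (N-acyl bond).** A one-flask mixed-anhydride acylation via 10.

**7 to 6 to 4 to 3 to 2 to 1 (ring A).** The enol silane 7 comes from kinetic enolisation of methyl ketone 6. The C5–C6 bond of 6 is cut to enol triflate 4 and an acetyl anion equivalent delivered by palladium-catalysed coupling (via 5). Triflate 4 comes from ketone 3, whose only alpha hydrogen sits on the carbon that becomes C10. Ketone 3 is the methylation product of mono-ketal 2, and 2 comes from symmetrical dione 1, which already contains the C4 gem-dimethyl group and both ring A oxygens.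

## Alternatives that were turned down

**Alternative 1: intramolecular Diels–Alder reaction with a chiral auxiliary.** The disconnection cuts C5–C10 and C8–C9, so that rings A and B are closed together from an open-chain triene: a Z-configured 6-silyloxy diene (C5=C6–C7=C8) tethered through C4–C1 to an E-enoyl oxazolidinone (C9=C10). Promotion by a dialkylaluminium chloride would give the trans-fused adduct A1, which needs a Saegusa-type dehydrogenation to reach the enone.
- For: one step creates both rings and sets C5, C9 and C10 relative to each other in a single transition state, under auxiliary control of a well-established kind. On stereochemistry this is stronger than the chosen route, which sets C5 and C9 later by protonation.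
- Against: the triene must be assembled linearly with the C3 stereocentre and the C4 quaternary carbon already in place, and with control of two alkene geometries, one of them an enol silane next to a quaternary carbon.
- Against: the C5–C10 bond joins a carbon flanked by C4 to a carbon that becomes quaternary, two sources of chirality have to be matched, the auxiliary is stoichiometric, and the C8 stereocentre is made only to be destroyed.
- In exchange, the chosen strategy uses two achiral partners made in five steps and one step, takes its chirality from a catalyst, and delivers C8 already at the alkene oxidation level.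

**Alternative 2: catalytic asymmetric quinone Diels–Alder reaction.** The disconnection cuts C1–C10 and C4–C5, closing ring A: the diene A3 adds to the methyl-substituted double bond of quinone A2 under a chiral oxazaborolidinium Lewis acid to give the cis-fused adduct A4.
- For: a single step from two commercial compounds gives C10, the C6 ketone, C7=C8 and C12, with a catalyst class that has strong precedent on quinones. In speed to the bicyclic core and in precedent of the key step this beats the chosen route.
- Against: A3 carries a cis methyl at the reacting terminus, so its s-cis population is low and cationic side reactions under strong Lewis acids are likely, and the C4–C5 bond must form at that gem-dimethyl end.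
- Against: C9 arrives as a ketone between C10 and C8 and must be homologated to CH–CH2O with control of C9 in the presence of the C6 carbonyl.
- Against: the C3 oxygen must be introduced on C2=C3 at the carbon next to the quaternary centre, against the usual regiochemistry, and axially. C5 also needs epimerisation, though that is easy.
- In exchange, the chosen strategy carries C11 and the C3 oxygen from the start and needs no C–C bond formation after the key step.

**Alternative 3: Stetter desymmetrisation of a cyclohexadienone.** The disconnection cuts C5–C6: a chiral triazolium carbene converts the aldehyde of A5 into an acyl anion equivalent that adds to one of the two enantiotopic beta carbons of the dienone, closing ring B and giving the cis-fused enedione A6.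
- For: this reaction class is known to give high enantioselectivity on 4,4-disubstituted dienones, and it sets C10 (and C5) organocatalytically. Its precedent is firmer than that of the chosen key step.
- Against: A6 is a bare skeleton. It lacks the C4 gem-dimethyl group, the C8 methyl and C11, and has the wrong ring fusion and no C7=C8. The C9 carbonyl to be elaborated is neopentyl, and ring A needs reduction of C1=C2 and of C3 as well, so the sequence after the key step is at least twice as long as in the chosen route.
- In exchange, the chosen cycloaddition brings in C7, C8, C9, C11 and C12 with the final substitution pattern in one step.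

Key step: step 7

Remarks on the chemistry: the descriptors 3S, 5S, 9R, 10S are read from the target SMILES and all structures are drawn in that enantiomeric series. Metal enolates, organolithiums and the Mitsunobu phosphonium species are treated as part of the mechanism of their step and are not numbered.

## Route

Step 1
Reactants: 1 2,2-dimethylcyclohexane-1,3-dione
Product: 2 6,6-dimethyl-1,4-dioxaspiro[4.5]decan-7-one
Conditions: HO(CH2)2OH (1.05 equiv), p-TsOH·H2O (cat.), benzene, reflux, azeotropic removal of water
Reagents that add atoms: ethylene glycol, OCCO
Why: Acid-catalysed ketalisation; the dione is symmetrical, so either carbonyl gives the same mono-ketal, and the second carbonyl, now flanked by the quaternary carbon and the dioxolane, ketalises much more slowly.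

Step 2
Reactants: 2 6,6-dimethyl-1,4-dioxaspiro[4.5]decan-7-one
Product: 3 6,6,8-trimethyl-1,4-dioxaspiro[4.5]decan-7-one (racemic)
Conditions: LiN(i-Pr)2, THF, −78 °C; MeI, −78 → 0 °C
Reagents that add atoms: iodomethane, CI
Why: Kinetic enolate alkylation; the only enolisable position is the CH2 group (future C10), because the other alpha carbon is quaternary. The new stereocentre is racemic and is erased in step 3.

Step 3
Reactants: 3 6,6,8-trimethyl-1,4-dioxaspiro[4.5]decan-7-one
Product: 4 6,6,8-trimethyl-1,4-dioxaspiro[4.5]dec-7-en-7-yl trifluoromethanesulfonate
Conditions: KN(SiMe3)2, THF, −78 → 0 °C; PhNTf2, 0 °C → rt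
Reagents that add atoms: N-phenylbis(trifluoromethanesulfonimide), O=S(=O)(N(c1ccccc1)S(=O)(=O)C(F)(F)F)C(F)(F)F
Why: Enolate O-sulfonylation; the single remaining alpha hydrogen allows only one enolate, so the tetrasubstituted enol triflate forms as one regioisomer, as is known for 2,2,6-trimethylcyclohexanones.

Step 4
Reactants: 4 6,6,8-trimethyl-1,4-dioxaspiro[4.5]dec-7-en-7-yl trifluoromethanesulfonate
Product: 6 1-(6,6,8-trimethyl-1,4-dioxaspiro[4.5]dec-7-en-7-yl)ethan-1-one, via ethoxyvinyl diene 5 (not isolated)
Conditions: Bu3SnC(OEt)=CH2, Pd(PPh3)4 (5 mol %), CuCl, LiCl, DMSO, 60 °C; then 0.5 M HCl, THF, 0 °C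
Reagents that add atoms: tributyl(1-ethoxyethenyl)stannane, CCCC[Sn](CCCC)(CCCC)C(=C)OCC; water, O
Why: Stille coupling in its copper chloride and lithium chloride promoted form, chosen because both neighbours of the triflate carbon are fully substituted. The enol ether 5 is hydrolysed by cold dilute acid far faster than the neopentyl dioxolane, so the ketal survives.

Step 5
Reactants: 6 1-(6,6,8-trimethyl-1,4-dioxaspiro[4.5]dec-7-en-7-yl)ethan-1-one
Product: 7 tert-butyldimethyl{[1-(6,6,8-trimethyl-1,4-dioxaspiro[4.5]dec-7-en-7-yl)ethenyl]oxy}silane
Conditions: KN(SiMe3)2, THF, −78 °C; t-BuMe2SiCl, −78 → 0 °C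
Reagents that add atoms: tert-butyldimethylsilyl chloride, CC(C)(C)[Si](C)(C)Cl
Why: Kinetic enolisation and O-silylation; the acetyl methyl is the most accessible acidic site, and gamma deprotonation is disfavoured because the acetyl group is twisted out of conjugation with the tetrasubstituted alkene, so the cross-conjugated 2-silyloxydiene results.

Step 6
Reactants: 8 but-2-ynoic acid; 9 oxazolidin-2-one
Product: 11 3-(but-2-ynoyl)oxazolidin-2-one, via mixed pivalic anhydride 10 (not isolated)
Conditions: t-BuCOCl, Et3N, THF, −20 °C; then 9, LiCl, −20 °C → rt
Reagents that add atoms: none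
Why: N-acylation of an oxazolidinone through a mixed anhydride with lithium chloride and triethylamine; attack occurs at the unhindered ynoyl carbonyl of 10, not at the pivaloyl carbonyl.

Step 7
Reactants: 7 tert-butyldimethyl{[1-(6,6,8-trimethyl-1,4-dioxaspiro[4.5]dec-7-en-7-yl)ethenyl]oxy}silane; 11 3-(but-2-ynoyl)oxazolidin-2-one
Product: 12 3-[(10R)-6-(tert-butyldimethylsilyloxy)-3,3-(ethylenedioxy)drima-5,8-dien-11-oyl]oxazolidin-2-one
Conditions: Cu(OTf)2 (10 mol %), t-Bu-box (11 mol %, the enantiomer that furnishes 10R), 4 Å molecular sieves, CH2Cl2, −20 °C → rt
Reagents that add atoms: none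
Why: Proposed new method: imide 11 binds divalent copper through both carbonyl oxygens, which lowers the LUMO of the alkyne π bond conjugated with the acyl group; the electron-rich terminus C7 of the silyloxydiene bonds first to the beta alkyne carbon C8, and the resulting silyloxy-stabilised allyl cation and copper allenolate (or the equivalent highly asynchronous transition state) collapse by C9–C10 bond formation, so the net change is a [4+2] cycloaddition; the closest known reaction types are the thermal Diels–Alder reaction of 2,6,6-trimethyl-1-vinylcyclohexenes with acetylenic esters and the copper–bisoxazoline-catalysed Diels–Alder and Mukaiyama–Michael reactions of N-acyloxazolidinones, neither of which has been run with an alkynoyl imide on a diene this hindered. Ring B is closed as a six-membered ring by suprafacial [4π+2π] addition, which in the stepwise limit is a 6-endo-trig attack of C9 on C10. The regiochemistry is electronic: the silyloxy group on C6 makes C7 the nucleophilic end and the imide makes C8 the electrophilic end, so the methyl-bearing carbon becomes C8 and the acyl-bearing carbon becomes C9. An alkyne has no endo or exo issue and leaves C8=C9 fully substituted, so C10 is the only new stereocentre. The diene is achiral, and the face of C10 is chosen by the tert-butyl groups of the ligand, which block one face of the square-planar chelate, together with the expected preference of ring A to lie over the oxazolidinone side, away from the ligand; the ligand enantiomer is selected so that the open face leads to the 10R adduct 12. The silyl group stays on oxygen throughout, so no turnover additive is needed and the C6 oxygen emerges as a silyl enol ether that fixes the C5=C6 double bond.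

Step 8
Reactants: 12 3-[(10R)-6-(tert-butyldimethylsilyloxy)-3,3-(ethylenedioxy)drima-5,8-dien-11-oyl]oxazolidin-2-one
Product: 13 (10S)-6-(tert-butyldimethylsilyloxy)-3,3-(ethylenedioxy)drima-5,8-dien-11-ol
Conditions: LiBH4, MeOH (1 equiv), Et2O/THF, 0 °C; NaHCO3 work-up
Reagents that add atoms: none
Why: Reductive cleavage of an N-acyloxazolidinone to the primary alcohol; the enol silane and the dioxolane are inert to borohydride, and the fully substituted beta carbon rules out conjugate reduction. The descriptor at C10 changes only because the priorities change.

Step 9
Reactants: 13 (10S)-6-(tert-butyldimethylsilyloxy)-3,3-(ethylenedioxy)drima-5,8-dien-11-ol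
Product: 16 (5S,9R,10S)-11-hydroxydrim-7-ene-3,6-dione, via deconjugated keto ketal 14 (not isolated), via deconjugated diketone 15 (not isolated)
Conditions: 1 M HCl, THF, rt; stopped as soon as conjugation is complete
Reagents that add atoms: water, O
Why: Enol ether and ketal hydrolysis followed by acid-catalysed isomerisation of a β,γ- to an α,β-unsaturated ketone: the proton enters C5 on the face away from the C10 methyl (trans fusion, also the expected thermodynamic arrangement alpha to the C6 ketone) to give 14, loss of the dioxolane gives 15, and enolisation towards C7 with γ-protonation of the dienol at C9 moves the double bond into conjugation. The C9 proton should arrive axially on the face opposite the axial C10 methyl, which leaves C11 cis to that methyl as in the target; the order of the last two events does not matter.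

Step 10
Reactants: 16 (5S,9R,10S)-11-hydroxydrim-7-ene-3,6-dione
Product: 17 (3S,5S,6S,9R,10S)-drim-7-ene-3,6,11-triol
Conditions: LiBH(s-Bu)3 (4 equiv), THF, −78 → 0 °C; then NaOH aq, H2O2, 0 °C
Reagents that add atoms: none
Why: Bulky trialkylborohydride reduction: equatorial attack on the C3 ketone of the trans-decalin gives the axial 3S alcohol. The hindered, β,β-disubstituted enone is expected to be reduced 1,2 from the face opposite the two axial methyl groups (not 1,4), and its C6 configuration is of no consequence because step 11 removes it; any material that keeps the C6 ketone is already 18.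

Step 11
Reactants: 17 (3S,5S,6S,9R,10S)-drim-7-ene-3,6,11-triol
Product: 18 (3S,5S,9R,10S)-3,11-dihydroxydrim-7-en-6-one
Conditions: MnO2 (activated, excess), CH2Cl2, rt
Reagents that add atoms: none
Why: Allylic alcohol oxidation with MnO2: only the C6 carbinol is allylic, so the saturated C3 alcohol and the homoallylic primary C11 alcohol are left alone; no stereocentre other than the discarded C6 is touched.

Step 12
Reactants: 18 (3S,5S,9R,10S)-3,11-dihydroxydrim-7-en-6-one; 19 umbelliferone (7-hydroxy-2H-chromen-2-one)
Product: 20 ferocaulidin, (3S,5S,9R,10S)-3-hydroxy-11-[(2-oxo-2H-chromen-7-yl)oxy]drim-7-en-6-one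
Conditions: PPh3, DIAD, THF, 0 °C → rt
Reagents that add atoms: none
Why: Mitsunobu etherification: the phenol is acidic enough to be a competent partner, the primary C11 alcohol is activated in preference to the axial neopentyl C3 alcohol, and the near-neutral medium avoids base-induced loss of aryloxide across C9–C11. No stereocentre is involved.

## Compound list

1 | 2,2-dimethylcyclohexane-1,3-dione | CC1(C)C(=O)CCCC1=O | starting material
2 | 6,6-dimethyl-1,4-dioxaspiro[4.5]decan-7-one | CC1(C)C(=O)CCCC12OCCO2 | intermediate
3 | 6,6,8-trimethyl-1,4-dioxaspiro[4.5]decan-7-one (racemic) | CC1CCC2(OCCO2)C(C)(C)C1=O | intermediate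
4 | 6,6,8-trimethyl-1,4-dioxaspiro[4.5]dec-7-en-7-yl trifluoromethanesulfonate | CC1=C(OS(=O)(=O)C(F)(F)F)C(C)(C)C2(OCCO2)CC1 | intermediate
5 | 7-(1-ethoxyethenyl)-6,6,8-trimethyl-1,4-dioxaspiro[4.5]dec-7-ene | CCOC(=C)C1=C(C)CCC2(OCCO2)C1(C)C | intermediate (not isolated)
6 | 1-(6,6,8-trimethyl-1,4-dioxaspiro[4.5]dec-7-en-7-yl)ethan-1-one | CC(=O)C1=C(C)CCC2(OCCO2)C1(C)C | intermediate
7 | tert-butyldimethyl{[1-(6,6,8-trimethyl-1,4-dioxaspiro[4.5]dec-7-en-7-yl)ethenyl]oxy}silane | C=C(O[Si](C)(C)C(C)(C)C)C1=C(C)CCC2(OCCO2)C1(C)C | intermediate
8 | but-2-ynoic acid | CC#CC(=O)O | starting material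
9 | oxazolidin-2-one | O=C1NCCO1 | starting material
10 | but-2-ynoic 2,2-dimethylpropanoic anhydride | CC#CC(=O)OC(=O)C(C)(C)C | intermediate (not isolated)
11 | 3-(but-2-ynoyl)oxazolidin-2-one | CC#CC(=O)N1CCOC1=O | intermediate
12 | 3-[(10R)-6-(tert-butyldimethylsilyloxy)-3,3-(ethylenedioxy)drima-5,8-dien-11-oyl]oxazolidin-2-one | CC1=C(C(=O)N2CCOC2=O)[C@]3(C)CCC4(OCCO4)C(C)(C)C3=C(O[Si](C)(C)C(C)(C)C)C1 | intermediate
13 | (10S)-6-(tert-butyldimethylsilyloxy)-3,3-(ethylenedioxy)drima-5,8-dien-11-ol | CC1=C(CO)[C@]2(C)CCC3(OCCO3)C(C)(C)C2=C(O[Si](C)(C)C(C)(C)C)C1 | intermediate
14 | (5S,10R)-3,3-(ethylenedioxy)-11-hydroxydrim-8-en-6-one | CC1=C(CO)[C@]2(C)CCC3(OCCO3)C(C)(C)[C@H]2C(=O)C1 | intermediate (not isolated)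
15 | (5S,10R)-11-hydroxydrim-8-ene-3,6-dione | CC1=C(CO)[C@]2(C)CCC(=O)C(C)(C)[C@H]2C(=O)C1 | intermediate (not isolated)
16 | (5S,9R,10S)-11-hydroxydrim-7-ene-3,6-dione | CC1=CC(=O)[C@@H]2C(C)(C)C(=O)CC[C@@]2(C)[C@@H]1CO | intermediate
17 | (3S,5S,6S,9R,10S)-drim-7-ene-3,6,11-triol | CC1=C[C@H](O)[C@@H]2C(C)(C)[C@@H](O)CC[C@@]2(C)[C@@H]1CO | intermediate
18 | (3S,5S,9R,10S)-3,11-dihydroxydrim-7-en-6-one | CC1=CC(=O)[C@@H]2C(C)(C)[C@@H](O)CC[C@@]2(C)[C@@H]1CO | intermediate
19 | umbelliferone (7-hydroxy-2H-chromen-2-one) | O=c1ccc2ccc(O)cc2o1 | starting material
20 | ferocaulidin, (3S,5S,9R,10S)-3-hydroxy-11-[(2-oxo-2H-chromen-7-yl)oxy]drim-7-en-6-one | CC1=CC(=O)[C@@H]2C(C)(C)[C@@H](O)CC[C@@]2(C)[C@@H]1COc1ccc2ccc(=O)oc2c1 | target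

## Step count and least certain steps

Total steps: 12. Longest linear sequence: 11 (steps 1–5 and 7–12); step 6 is a one-step side branch.

**Step 7 (key step).**
- What may go wrong: the sequence may stall after the first bond. C7 adds to C8, but the hindered C9–C10 closure is outrun by silyl transfer to triflate or by protonation, leaving an open-chain Michael adduct, or the Lewis acid simply desilylates the diene.
- What may go wrong: facial selection at C10 may be poor, because this bond forms late and at some distance from the ligand.
- Within the strategy, the first answer is the more Lewis acidic, non-nucleophilic [Cu(t-Bu-box)](SbF6)2 for stalling.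
- Fallback (known chemistry), from diene 7 and anhydride 10 back to alcohol 13: anhydride 10 is used to acylate (S)-4-benzyloxazolidin-2-one as in step 6, giving (4S)-4-benzyl-3-(but-2-ynoyl)oxazolidin-2-one F1. F1 and 7 are heated without catalyst (toluene, sealed vessel, 120–150 °C, a trace of 2,6-di-tert-butyl-4-methylphenol), a thermal Diels–Alder reaction of the kind known for 2,6,6-trimethyl-1-vinylcyclohexenes and acetylenic carbonyl compounds. No facial control is counted on. The two C10 diastereomers, (4S)-4-benzyl-3-[(10R)-6-(tert-butyldimethylsilyloxy)-3,3-(ethylenedioxy)drima-5,8-dien-11-oyl]oxazolidin-2-one F2 and its 10S isomer (4S)-4-benzyl-3-[(10S)-6-(tert-butyldimethylsilyloxy)-3,3-(ethylenedioxy)drima-5,8-dien-11-oyl]oxazolidin-2-one F3, are separated on base-washed silica. F2 is reduced with LiBH4 as in step 8, which releases the auxiliary and gives 13.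

**Step 9.**
- What may go wrong: ionisation of the tetrasubstituted allylic alcohol before the double bond has moved.
- What may go wrong: protonation of C9 from the wrong face, or slow equilibration of C9 (and C5) through the dienol while the hindered dioxolane is still being cleaved.
- Fallback, from 13 back to 16: the cascade is run as above and the C9 epimer, (5S,9S,10S)-11-hydroxydrim-7-ene-3,6-dione F4, is separated from 16 by chromatography. F4 is then equilibrated through its extended dienolate (DBU, toluene, rt), the known base epimerisation at the gamma position of drim-7-ene carbonyl compounds, and the mixture is separated again and recycled. Hydroxide is a poor leaving group, so elimination across C9–C11 is not expected at this stage. The position of the equilibrium is not known, so each pass returns only its thermodynamic share of 16.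

**Step 8.**
- What may go wrong: hydride attack at the ring carbonyl of the oxazolidinone (ring opening to a hydroxyethyl amide) instead of the shielded exocyclic carbonyl, or no reaction at all.
- Fallback, from 12 back to 13: LiOH/H2O2 in THF/H2O at 0 °C, which cleaves the exocyclic acyl group even when it is hindered, gives (10R)-6-(tert-butyldimethylsilyloxy)-3,3-(ethylenedioxy)drima-5,8-dien-11-oic acid F5 after a work-up buffered near pH 5 to spare the enol silane. LiAlH4 in Et2O at 0 °C then reduces the acid to 13.

**Step 12.**
- What may go wrong: slow substitution at the β-branched C11, next to C9 and the quaternary C10, which would let elimination across C9–C11 (the C9 hydrogen is vinylogously acidic) or alkylation of the hydrazide compete.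
- Fallback, from 18 back to 20: Tf2O (1.05 equiv) and 2,6-lutidine in CH2Cl2 at −78 °C convert only the primary alcohol into [(3S,5S,9R,10S)-3-hydroxy-6-oxodrim-7-en-11-yl] trifluoromethanesulfonate F6. This is treated without storage with umbelliferone 19 and K2CO3 in MeCN at 0 °C, a sulfonate displacement that is fast even at hindered primary carbon, to give 20.

**Step 4.**
- What may go wrong: slow oxidative addition and transmetalation at the doubly flanked triflate, so that protodestannylation of the tin reagent or reduction of the triflate takes over; partial loss of the ketal during the acid hydrolysis.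
- Fallback, from ketone 3 back to methyl ketone 6 (Shapiro reaction, bypassing 4 and 5): 3 is condensed with 2,4,6-triisopropylbenzenesulfonohydrazide to give N'-[(7E)-6,6,8-trimethyl-1,4-dioxaspiro[4.5]decan-7-ylidene]-2,4,6-tri(propan-2-yl)benzenesulfonohydrazide F7. Treatment with n-BuLi (2.2 equiv, THF, −78 → 0 °C) gives the vinyllithium; the only alpha hydrogen is on the methyl-bearing carbon, so lithium ends up on the carbon that must carry the acetyl group. Quenching with N-methoxy-N-methylacetamide at −78 °C gives 6.

## Further compounds

F1 | step 7 | (4S)-4-benzyl-3-(but-2-ynoyl)oxazolidin-2-one | CC#CC(=O)N1[C@@H](Cc2ccccc2)COC1=O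
F2 | step 7 | (4S)-4-benzyl-3-[(10R)-6-(tert-butyldimethylsilyloxy)-3,3-(ethylenedioxy)drima-5,8-dien-11-oyl]oxazolidin-2-one | CC1=C(C(=O)N2[C@@H](Cc3ccccc3)COC2=O)[C@]4(C)CCC5(OCCO5)C(C)(C)C4=C(O[Si](C)(C)C(C)(C)C)C1
F3 | step 7 | (4S)-4-benzyl-3-[(10S)-6-(tert-butyldimethylsilyloxy)-3,3-(ethylenedioxy)drima-5,8-dien-11-oyl]oxazolidin-2-one | CC1=C(C(=O)N2[C@@H](Cc3ccccc3)COC2=O)[C@@]4(C)CCC5(OCCO5)C(C)(C)C4=C(O[Si](C)(C)C(C)(C)C)C1
F4 | step 9 | (5S,9S,10S)-11-hydroxydrim-7-ene-3,6-dione (C9 epimer of 16) | CC1=CC(=O)[C@@H]2C(C)(C)C(=O)CC[C@@]2(C)[C@H]1CO
F5 | step 8 | (10R)-6-(tert-butyldimethylsilyloxy)-3,3-(ethylenedioxy)drima-5,8-dien-11-oic acid | CC1=C(C(=O)O)[C@]2(C)CCC3(OCCO3)C(C)(C)C2=C(O[Si](C)(C)C(C)(C)C)C1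
F6 | step 12 | [(3S,5S,9R,10S)-3-hydroxy-6-oxodrim-7-en-11-yl] trifluoromethanesulfonate | CC1=CC(=O)[C@@H]2C(C)(C)[C@@H](O)CC[C@@]2(C)[C@@H]1COS(=O)(=O)C(F)(F)F
F7 | step 4 | N'-[(7E)-6,6,8-trimethyl-1,4-dioxaspiro[4.5]decan-7-ylidene]-2,4,6-tri(propan-2-yl)benzenesulfonohydrazide | CC1CCC2(OCCO2)C(C)(C)/C1=N/NS(=O)(=O)c1c(C(C)C)cc(C(C)C)cc1C(C)C
A1 | alternative 1 | trans-fused cycloadduct, (4R)-4-benzyl-3-[3,6-bis(tert-butyldimethylsilyloxy)drim-6-en-11-oyl]oxazolidin-2-one with the target configuration at C3, C5, C9 and C10 | C[C@@H]1C=C(O[Si](C)(C)C(C)(C)C)[C@@H]2C(C)(C)[C@@H](O[Si](C)(C)C(C)(C)C)CC[C@@]2(C)[C@@H]1C(=O)N1C(=O)OC[C@H]1Cc1ccccc1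
A2 | alternative 2 | 2,6-dimethyl-1,4-benzoquinone | CC1=CC(=O)C=C(C)C1=O
A3 | alternative 2 | 4-methylpenta-1,3-diene | C=CC=C(C)C
A4 | alternative 2 | cis-fused 11-nor-drima-2,7-diene-6,9-dione (C5 epimer of the target series) | CC1=CC(=O)[C@H]2C(C)(C)C=CC[C@@]2(C)C1=O
A5 | alternative 3 | 4-methyl-4-[2-(3-oxopropyl)-1,3-dioxolan-2-yl]cyclohexa-2,5-dien-1-one | O=CCCC1(OCCO1)C2(C)C=CC(=O)C=C2
A6 | alternative 3 | cis-fused 8a'-methyl-3',4a',5',8a'-tetrahydro-2'H-spiro[1,3-dioxolane-2,1'-naphthalene]-4',6'-dione | C1CC(=O)[C@H]2CC(=O)C=C[C@@]2(C)C13OCCO3
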